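**Plan**

1. Retrosynthesis: the side chain is cut at C12–C13 (alkyl–butenolide coupling) and at C9–C11 (vinylation of a C9 enol triflate). The C2 and C6 carbinols and H5 go back to the C2=C3 and C5=C6 alkenes, C19 to an ester, and C4 is cut at C4–C18 and C4–C19. Ring B is then opened at C5–C6 and C8–C9, and C9–C10 is cut last.
2. Forward: ring A is bought as 3-methylcyclohex-2-enone. Nitromethane supplies C9, and crotonaldehyde (C8, C17, C7, C6) is annulated onto C9 and C5 so that ring B closes at C5–C6. The bought butenolide ring is joined last.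
3. Enabling feature: C5 is the α-CH2 of the ring-A ketone (C4) and lies 1,3 to the nitronate carbon C9 across the quaternary C10, so a four-carbon enal can bridge the two donors. Of all aldol modes only C5→C6 gives a six-membered ring that can dehydrate.
4. The closure leaves a cross-conjugated C4(=O)–C5=C6 unit with C5 trigonal. Enol triflation, carbonylation and deconjugative methylation turn it into C4(Me)(CO2Me) flanked by C2=C3 and C5=C6.
5. Stereochemistry: C10 comes from an amine-catalysed nitro-Michael addition (step 1). C4 is set by methylation anti to the angular methyl C20. C2, C5 and C6 are set together in one hydroboration from the α-face, which the axial C19 and C20 groups leave open.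

Key step: step 2

Remark: atoms carry labdane numbers (C1–C20; angular methyl C20 is β). C8 and C9 of compounds 5–7 arise as epimer mixtures that are erased in steps 3 and 4, so their SMILES leave these two centres open.

**Route**

Step 1
Reactants: 1 3-methylcyclohex-2-en-1-one; 2 nitromethane
Product: 3 (S)-3-methyl-3-(nitromethyl)cyclohexan-1-one
Conditions: 9-amino-9-deoxy-epi-cinchona primary amine (10 mol%, pseudoenantiomer chosen for the S product), PhCO2H (30 mol%), MeNO2 (5 equiv), PhMe, ca. 9 kbar, rt
Reagents that add atoms: none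
Why: Iminium activation of the enone lets the nitronate add to C10 on the face fixed by the cinchona scaffold (organocatalytic asymmetric nitro-Michael addition to a β-substituted cyclic enone), so the quaternary centre C10 should be set by catalyst control.

Step 2
Reactants: 3 (S)-3-methyl-3-(nitromethyl)cyclohexan-1-one; 4 (E)-but-2-enal
Product: 6 (4aS)-4a,6-dimethyl-5-nitro-3,4,4a,5,6,7-hexahydronaphthalen-1(2H)-one, via nitro keto aldehyde 5 (not isolated)
Conditions: 4 (1.5 equiv), (±)-α,α-diphenylprolinol trimethylsilyl ether (20 mol%), PhCO2H (20 mol%), MeOH, rt; then solvent switch to PhMe, TsOH·H2O (30 mol%), 80 °C, −H2O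
Reagents that add atoms: none
Why: The bulky secondary amine turns 4 into its iminium ion but does not condense with the ring ketone, and the nitronate of 3 (its only acidic C–H) adds through C9 to the β-carbon, forming C8–C9 in a Hayashi–Jørgensen-type nitro-Michael addition that gives 5. With acid the enol of the ring-A ketone attacks the aldehyde through C5 and the aldol dehydrates to the conjugated enone; this is a Robinson-type intramolecular aldol condensation, 6-(enolexo)-exo-trig, and it closes ring B at C5–C6. The new centres C8 and C9 form without control, which is harmless because C9 becomes a ketone in step 3 and C8 an sp2 carbon in step 4, while C10 is untouched. The selectivity needed is constitutional: closure through C3 would need an eight-membered ring, and closure of the aldehyde enol (C7) onto the C4 ketone gives a bicyclo[3.3.1] aldol that cannot dehydrate without a bridgehead double bond and so reverts, leaving only the C5–C6 mode to drain to a stable enone. The C5=C6 bond keeps C5 trigonal, which postpones the ring-fusion centre to step 7, where reagent approach can set it trans.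

Step 3
Reactants: 6 (4aS)-4a,6-dimethyl-5-nitro-3,4,4a,5,6,7-hexahydronaphthalen-1(2H)-one
Product: 7 (4aS)-4a,6-dimethyl-3,4,4a,7-tetrahydronaphthalene-1,5(2H,6H)-dione
Conditions: NaOMe (1.1 equiv), MeOH, 0 °C; then aq. TiCl3 (4 equiv), NH4OAc buffer (pH 5–6), 0 °C → rt
Reagents that add atoms: water, O
Why: A Nef reaction in its titanium trichloride form should reduce the C9 nitronate to the imine and hydrolyse it to the C9 ketone under buffered conditions that leave the enone and C10 alone.

Step 4
Reactants: 7 (4aS)-4a,6-dimethyl-3,4,4a,7-tetrahydronaphthalene-1,5(2H,6H)-dione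
Product: 8 (4aS)-4a,6-dimethyl-3,4,4a,7-tetrahydronaphthalene-1,5-diyl bis(trifluoromethanesulfonate)
Conditions: KN(SiMe3)2 (2.4 equiv), THF, −78 °C; PhNTf2 (2.5 equiv), −78 → 0 °C
Reagents that add atoms: N-phenylbis(trifluoromethanesulfonimide), O=S(=O)(N(c1ccccc1)S(=O)(=O)C(F)(F)F)C(F)(F)F
Why: Kinetic α′-deprotonation of the enone at C3 and deprotonation of the C9 ketone at its only α-hydrogen (C8), followed by O-sulfonylation (enol triflate formation), should give the C3=C4(OTf)–C5=C6 dienyl triflate and the C8=C9 enol triflate, and removes the C8 stereocentre.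

Step 5
Reactants: 8 (4aS)-4a,6-dimethyl-3,4,4a,7-tetrahydronaphthalene-1,5-diyl bis(trifluoromethanesulfonate)
Product: 9 methyl (4aS)-4a,6-dimethyl-5-(trifluoromethanesulfonyloxy)-3,4,4a,7-tetrahydronaphthalene-1-carboxylate
Conditions: Pd(OAc)2 (5 mol%), PPh3 (10 mol%), CO (1 atm), MeOH, Et3N, DMF, rt
Reagents that add atoms: carbon monoxide, [C-]#[O+]; methanol, CO
Why: Palladium-catalysed methoxycarbonylation of an enol triflate should occur only at C4, because that conjugated dienyl triflate has a CH neighbour, whereas the C9 triflate sits between the quaternary C10 and a tetrasubstituted alkene carbon and undergoes oxidative addition far more slowly.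

Step 6
Reactants: 9 methyl (4aS)-4a,6-dimethyl-5-(trifluoromethanesulfonyloxy)-3,4,4a,7-tetrahydronaphthalene-1-carboxylate
Product: 10 methyl (1S,4aS)-1,4a,6-trimethyl-5-(trifluoromethanesulfonyloxy)-1,4,4a,7-tetrahydronaphthalene-1-carboxylate
Conditions: LiN(iPr)2 (1.2 equiv), DMPU, THF, −78 °C; MeI, −78 → −30 °C
Reagents that add atoms: iodomethane, CI
Why: Removal of the γ-hydrogen at C2 gives a cross-conjugated ester dienolate that alkylates at its α-carbon C4 (deconjugative α-alkylation), moving the ring-A alkene to C2=C3; MeI should approach anti to the pseudoaxial angular methyl C20, so the new methyl C18 ends α and the ester C19 β.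

Step 7
Reactants: 10 methyl (1S,4aS)-1,4a,6-trimethyl-5-(trifluoromethanesulfonyloxy)-1,4,4a,7-tetrahydronaphthalene-1-carboxylate
Product: 12 methyl 2α,6α-dihydroxy-9-(trifluoromethanesulfonyloxy)-11,12,13,14,15,16-hexanorlabd-8-en-19-oate, via bis(organoborane) 11 (not isolated)
Conditions: 9-BBN (1.5 equiv), THF, 0 → 50 °C; BH3·THF (3 equiv), 0 °C → rt; then 30% H2O2, aq. NaOAc, 0 °C → rt
Reagents that add atoms: hydrogen peroxide, OO
Why: In this hydroboration–oxidation 9-BBN should add to C2=C3 with boron on C2 (away from quaternary C4) and BH3 to C5=C6 with boron on C6, both syn from the α-face because the β-face carries the pseudoaxial C19 ester and the axial C20 methyl; oxidation with retention then gives 2α-OH, 6α-OH and 5α-H (trans ring fusion), three stereocentres in one operation.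

Step 8
Reactants: 12 methyl 2α,6α-dihydroxy-9-(trifluoromethanesulfonyloxy)-11,12,13,14,15,16-hexanorlabd-8-en-19-oate
Product: 13 methyl 2α,6α-dihydroxy-13,14,15,16-tetranorlabda-8,11-dien-19-oate
Conditions: CH2=CHSnBu3 (1.5 equiv), Pd(PPh3)4 (5 mol%), LiCl (3 equiv), CuI (10 mol%), DMF, 80 °C
Reagents that add atoms: tributyl(vinyl)stannane, C=C[Sn](CCCC)(CCCC)CCCC
Why: A Stille coupling of the hindered C9 enol triflate, helped by LiCl and CuI, should install C11=C12 with the free hydroxyls tolerated and no stereocentre touched.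

Step 9
Reactants: 13 methyl 2α,6α-dihydroxy-13,14,15,16-tetranorlabda-8,11-dien-19-oate
Product: 14 13,14,15,16-tetranorlabda-8,11-diene-2α,6α,19-triol
Conditions: LiAlH4 (4 equiv), THF, 0 °C → reflux; Fieser work-up
Reagents that add atoms: none
Why: Hydride reduction of the neopentyl axial ester should give the C19 primary alcohol without affecting the diene or any stereocentre.

Step 10
Reactants: 14 13,14,15,16-tetranorlabda-8,11-diene-2α,6α,19-triol; 15 4-bromofuran-2(5H)-one
Product: 17 2α,6α,19-trihydroxylabda-8,13-dien-15,16-olide (CNP0387838.1), via alkylborane 16 (not isolated)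
Conditions: 9-BBN (5 equiv, excess covers the three hydroxyls), THF, rt; then 15 (1.5 equiv), PdCl2(dppf) (5 mol%), AsPh3 (5 mol%), aq. K3PO4 (3 equiv), DMF, rt → 45 °C
Reagents that add atoms: none
Why: 9-BBN should add only to the terminal carbon C12 of the diene, and the primary alkylborane then undergoes alkyl Suzuki–Miyaura coupling with the β-bromobutenolide (C12–C13) under a phosphate base mild enough to spare the lactone.

**Compound list**

1 | 3-methylcyclohex-2-en-1-one | CC1=CC(=O)CCC1 | starting material
2 | nitromethane | C[N+](=O)[O-] | starting material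
3 | (S)-3-methyl-3-(nitromethyl)cyclohexan-1-one | [O-][N+](=O)C[C@@]1(C)CCCC(=O)C1 | intermediate
4 | (E)-but-2-enal (crotonaldehyde) | C/C=C/C=O | starting material
5 | 3-methyl-4-[(1S)-1-methyl-3-oxocyclohexyl]-4-nitrobutanal (C8/C9 epimers, not isolated) | O=CCC(C)C([N+](=O)[O-])[C@@]1(C)CCCC(=O)C1 | intermediate
6 | (4aS)-4a,6-dimethyl-5-nitro-3,4,4a,5,6,7-hexahydronaphthalen-1(2H)-one (C8/C9 epimers) | CC1C([N+](=O)[O-])[C@@]2(C)CCCC(=O)C2=CC1 | intermediate
7 | (4aS)-4a,6-dimethyl-3,4,4a,7-tetrahydronaphthalene-1,5(2H,6H)-dione (C8 epimers) | CC1C(=O)[C@@]2(C)CCCC(=O)C2=CC1 | intermediate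
8 | (4aS)-4a,6-dimethyl-3,4,4a,7-tetrahydronaphthalene-1,5-diyl bis(trifluoromethanesulfonate) | CC1=C(OS(=O)(=O)C(F)(F)F)[C@@]2(C)CCC=C(OS(=O)(=O)C(F)(F)F)C2=CC1 | intermediate
9 | methyl (4aS)-4a,6-dimethyl-5-(trifluoromethanesulfonyloxy)-3,4,4a,7-tetrahydronaphthalene-1-carboxylate | CC1=C(OS(=O)(=O)C(F)(F)F)[C@@]2(C)CCC=C(C(=O)OC)C2=CC1 | intermediate
10 | methyl (1S,4aS)-1,4a,6-trimethyl-5-(trifluoromethanesulfonyloxy)-1,4,4a,7-tetrahydronaphthalene-1-carboxylate (C18 α, C19 ester β) | CC1=C(OS(=O)(=O)C(F)(F)F)[C@@]2(C)CC=C[C@](C)(C(=O)OC)C2=CC1 | intermediate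
11 | 2α-(9-borabicyclo[3.3.1]nonan-9-yl)-6α-boranyl analogue of 12 (not isolated) | CC1=C(OS(=O)(=O)C(F)(F)F)[C@@]2(C)C[C@@H](B3C4CCCC3CCC4)C[C@](C)(C(=O)OC)[C@@H]2[C@@H](B)C1 | intermediate
12 | methyl 2α,6α-dihydroxy-9-(trifluoromethanesulfonyloxy)-11,12,13,14,15,16-hexanorlabd-8-en-19-oate (5α-H) | CC1=C(OS(=O)(=O)C(F)(F)F)[C@@]2(C)C[C@@H](O)C[C@](C)(C(=O)OC)[C@@H]2[C@@H](O)C1 | intermediate
13 | methyl 2α,6α-dihydroxy-13,14,15,16-tetranorlabda-8,11-dien-19-oate | CC1=C(C=C)[C@@]2(C)C[C@@H](O)C[C@](C)(C(=O)OC)[C@@H]2[C@@H](O)C1 | intermediate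
14 | 13,14,15,16-tetranorlabda-8,11-diene-2α,6α,19-triol | CC1=C(C=C)[C@@]2(C)C[C@@H](O)C[C@](C)(CO)[C@@H]2[C@@H](O)C1 | intermediate
15 | 4-bromofuran-2(5H)-one | O=C1C=C(Br)CO1 | starting material
16 | 12-(9-borabicyclo[3.3.1]nonan-9-yl)-13,14,15,16-tetranorlabd-8-ene-2α,6α,19-triol (not isolated; hydroxyls shown free) | CC1=C(CCB2C3CCCC2CCC3)[C@@]2(C)C[C@@H](O)C[C@](C)(CO)[C@@H]2[C@@H](O)C1 | intermediate
17 | 2α,6α,19-trihydroxylabda-8,13-dien-15,16-olide (CNP0387838.1) | CC1=C(CCC2=CC(=O)OC2)[C@@]2(C)C[C@@H](O)C[C@](C)(CO)[C@@H]2[C@@H](O)C1 | target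

**Step count**

Total: 10 steps. Longest linear sequence: 10 steps (1 → 17).

**Steps most likely to fail**

Step 5. The risk is loss of site selectivity in the oxidative addition, so that the hindered C9 enol triflate is carbonylated as well or the C4 triflate reacts sluggishly. The fallback differentiates the two positions by timing instead. It sets out from 7: kinetic mono-enolisation at C3 with LiN(iPr)2 (1.05 equiv, −78 °C) and trapping with PhNTf2 (1.0 equiv) should give (4aS)-4a,6-dimethyl-5-oxo-3,4,4a,5,6,7-hexahydronaphthalen-1-yl trifluoromethanesulfonate F1, in which C9 is still a ketone. The same Pd(OAc)2/PPh3/CO/MeOH carbonylation then gives methyl (4aS)-4a,6-dimethyl-5-oxo-3,4,4a,5,6,7-hexahydronaphthalene-1-carboxylate F2. Tf2O with 2,6-di-tert-butyl-4-methylpyridine in CH2Cl2 converts the C9 ketone into its only possible enol triflate without a strong base, and the route is rejoined at 9.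

Step 6. The risk is alkylation of the extended enolate at a terminus (C2 or C6) instead of the central C4, or an incomplete facial bias. The fallback uses the carboxylate dianion instead of the ester enolate. It sets out from 9: Me3SnOH (1,2-dichloroethane, 80 °C) cleaves the methyl ester to (4aS)-4a,6-dimethyl-5-(trifluoromethanesulfonyloxy)-3,4,4a,7-tetrahydronaphthalene-1-carboxylic acid F3 without harming the enol triflate. LiN(iPr)2 (2.2 equiv) then MeI should alkylate the dienediolate dianion at its α-carbon, giving (1S,4aS)-1,4a,6-trimethyl-5-(trifluoromethanesulfonyloxy)-1,4,4a,7-tetrahydronaphthalene-1-carboxylic acid F4. Esterification with Me3SiCHN2 in MeOH/PhMe returns to 10.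

Step 2. The risk is that the enal is consumed by self-condensation or by the ring ketone before the hindered nitronate adds, or that the Michael addition reverses, so the domino sequence stalls. The fallback masks the ketone and separates the two bond formations. It sets out from 3: ethylene glycol and TsOH (PhH, −H2O) give (7S)-7-methyl-7-(nitromethyl)-1,4-dioxaspiro[4.5]decane F5. A base-mediated nitro-Michael addition to 4 (DBU 10 mol%, MeCN, 0 °C) gives 3-methyl-4-[(7S)-7-methyl-1,4-dioxaspiro[4.5]decan-7-yl]-4-nitrobutanal F6, which is isolated. Aqueous HCl in THF followed by TsOH in PhMe at 80 °C removes the ketal and closes ring B, returning to 6.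

Further compounds
F1 | step 5 | (4aS)-4a,6-dimethyl-5-oxo-3,4,4a,5,6,7-hexahydronaphthalen-1-yl trifluoromethanesulfonate (C8 epimers) | CC1C(=O)[C@@]2(C)CCC=C(OS(=O)(=O)C(F)(F)F)C2=CC1
F2 | step 5 | methyl (4aS)-4a,6-dimethyl-5-oxo-3,4,4a,5,6,7-hexahydronaphthalene-1-carboxylate (C8 epimers) | CC1C(=O)[C@@]2(C)CCC=C(C(=O)OC)C2=CC1
F3 | step 6 | (4aS)-4a,6-dimethyl-5-(trifluoromethanesulfonyloxy)-3,4,4a,7-tetrahydronaphthalene-1-carboxylic acid | CC1=C(OS(=O)(=O)C(F)(F)F)[C@@]2(C)CCC=C(C(=O)O)C2=CC1
F4 | step 6 | (1S,4aS)-1,4a,6-trimethyl-5-(trifluoromethanesulfonyloxy)-1,4,4a,7-tetrahydronaphthalene-1-carboxylic acid | CC1=C(OS(=O)(=O)C(F)(F)F)[C@@]2(C)CC=C[C@](C)(C(=O)O)C2=CC1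
F5 | step 2 | (7S)-7-methyl-7-(nitromethyl)-1,4-dioxaspiro[4.5]decane | [O-][N+](=O)C[C@@]1(C)CCCC2(C1)OCCO2
F6 | step 2 | 3-methyl-4-[(7S)-7-methyl-1,4-dioxaspiro[4.5]decan-7-yl]-4-nitrobutanal (C8/C9 epimers) | O=CCC(C)C([N+](=O)[O-])[C@@]1(C)CCCC2(C1)OCCO2
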